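**Plan**

- Ring atoms are numbered as in cyclohex-1-ene-1-carboxylate: C1 carries CO2Me, C3 the acetate, C4 and C5 the 2-methylbutanoates, C6 is CH2. The retrosynthesis cuts the three ester C–O bonds (back to methyl shikimate), folds the C1=C2/C3–OH unit back into a C2–C3 epoxide, and then cuts C1–C6 and C4–C5 in one [4+2].
- Enabling feature: the ester carbon on C1 and the oxygen on C4 stand 1,4 across the ring and can be one O–C(=O) bridge. C1–C4 are then C3–C6 of 2H-pyran-2-one, and the target ring is the carbocycle of a 2-oxabicyclo[2.2.2]octene. C5–C6 (one oxygen on C5, CH2 at C6) is a monosubstituted alkene.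
- Polarity: a vinyl ester or ether would add the wrong way round (its CH2 to the oxygen-bearing terminus). The alkene is therefore methyl vinyl ketone, whose acetyl-bearing carbon bonds next to the ring oxygen; Baeyer–Villiger oxidation later turns C5–acetyl into C5–O with retention.
- Forward: an enantioselective Diels–Alder reaction closes the carbocycle (the lactone bridge is a temporary ring). One peracid step gives the 5-acetate and the 2,3-epoxide. Methoxide opens lactone and epoxide (E1cB) to methyl shikimate. Orthoester-directed acetylation of O3 and double esterification of O4/O5 finish the route.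
- Stereochemistry: C4 and C5 come from the catalyst and the endo rule of the cycloaddition. C3 is relayed by epoxidation on the lactone-bridge face. The side-chain centres are bought as (R)-2-methylbutanoic acid.

Key step: step 1

Remark: both 2-methylbutanoyl groups are read as (R) from the SMILES; (R)-2-methylbutanoic acid is assumed to be purchasable in enantiopure form.

**Route**

Step 1
Reactants: 1 2H-pyran-2-one; 2 but-3-en-2-one (methyl vinyl ketone)
Product: 3 (1R,4R,7R)-7-acetyl-2-oxabicyclo[2.2.2]oct-5-en-3-one
Conditions: 2 (3 equiv), (S)-1-(2-methylphenyl)-3,3-diphenyltetrahydro-1H,3H-pyrrolo[1,2-c][1,3,2]oxazaborole (20 mol %), HN(SO2CF3)2 (18 mol %), CH2Cl2, −40 → −10 °C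
Reagents that add atoms: none
Why: Proposed new method: the cationic boron binds the ketone of 2 and lowers its LUMO, and the activated enone adds to the diene C3=C4–C5=C6 of 1 in a concerted but asynchronous normal-demand Diels–Alder reaction, in which the enone β-carbon bonds first to C3, the nucleophilic terminus of the pyranone (the site of its electrophilic substitution, conjugated with the ring-oxygen lone pair), so that the acetyl-bearing carbon ends on C6 next to the ring oxygen. The closest known reactions are the thermal Diels–Alder additions of 2-pyranones to electron-poor alkenes and the oxazaborolidinium-catalysed enantioselective Diels–Alder additions of enones and acrylates to weak dienes such as butadiene, cyclohexa-1,3-diene and furan; new is the pairing of this catalyst class with an unactivated 2-pyranone. One ring, the carbocycle, is closed by the [4+2] itself across C3 and C6 of the pyranone, which leaves the lactone as the bridge of a 2-oxabicyclo[2.2.2]octene. The two bridgeheads are set together by the suprafacial addition, C7 by the endo rule (acetyl under the diene, hence syn to the new C5=C6 bridge and trans to the ring oxygen on the future cyclohexene), and the absolute sense of all three by the aryl-shielded face of the bound enone; the (S)-catalyst is proposed, its mirror image being the one to use should the sense prove opposite. The step needs regioselectivity (acetyl next to the oxygen-bearing bridgehead), which the polarity match should secure, endo selectivity, which Lewis acid activation should secure, and retention of the CO2 bridge, which the low temperature should secure.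

Step 2
Reactants: 3
Product: 5 (1S,4R,5R,6R,7R)-7-acetoxy-5,6-epoxy-2-oxabicyclo[2.2.2]octan-3-one, via epoxy ketone 4 (not isolated)
Conditions: 3-chloroperbenzoic acid (4 equiv), CH2Cl2, 40 °C
Reagents that add atoms: 3-chloroperbenzoic acid, OOC(=O)c1cccc(Cl)c1
Why: The peracid should do two jobs, Prilezhaev epoxidation of the strained cis-alkene from the face of the lactone bridge (the endo C7 substituent screens the other face, which places the future O3 cis to O4) and Baeyer–Villiger oxidation of the methyl ketone, in which the secondary ring carbon migrates in preference to methyl with retention at C7.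

Step 3
Reactants: 5
Product: 7 methyl (3R,4S,5R)-3,4,5-trihydroxycyclohex-1-ene-1-carboxylate (methyl shikimate), via ring-opened epoxy acetate 6 (not isolated)
Conditions: NaOMe (0.3 equiv), MeOH, 0 °C → rt; then AcOH (0.3 equiv)
Reagents that add atoms: methanol, CO
Why: Catalytic methoxide should open the strained lactone by transesterification (methyl ester on C1, free 4-OH) and cleave the 5-acetate, and the ester enolate at C1 should then open the adjacent epoxide at C2 by E1cB elimination (the cis epoxy alkoxide cannot undergo Payne rearrangement), which moves the unsaturation to C1=C2 and frees the 3-OH with the configuration fixed in step 2.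

Step 4
Reactants: 7
Product: 9 methyl (3R,4S,5R)-3-acetoxy-4,5-dihydroxycyclohex-1-ene-1-carboxylate, via cyclic orthoacetate 8 (not isolated)
Conditions: MeC(OMe)3 (1.2 equiv), pyridinium p-toluenesulfonate (5 mol %), CH2Cl2, rt; then AcOH/H2O (4:1), rt
Reagents that add atoms: trimethyl orthoacetate, COC(C)(OC)OC; water, O
Why: Orthoester exchange should engage only the cis-3,4-diol as a five-membered cyclic orthoacetate, and its mild acid hydrolysis should open through the hemi-orthoester to the ester on the pseudoaxial oxygen O3, the usual kinetic outcome for cis-diols on six-membered rings, leaving the equatorial 4-OH and the 5-OH free.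

Step 5
Reactants: 9; 10 (R)-2-methylbutanoic acid
Product: 12 methyl (3R,4S,5R)-3-acetoxy-4,5-bis{[(2R)-2-methylbutanoyl]oxy}cyclohex-1-ene-1-carboxylate (the target), via 5-O-monoester 11 (not isolated)
Conditions: 10 (3 equiv), N,N'-dicyclohexylcarbodiimide (3 equiv), 4-(dimethylamino)pyridine (0.2 equiv), CH2Cl2, 0 °C → rt
Reagents that add atoms: none
Why: Steglich esterification should acylate the unhindered 5-OH first and then the flanked 4-OH, while the low temperature and the small amount of nucleophilic catalyst limit 3→4 acetyl migration and epimerisation of the α-centre of the acid, which is carried in unchanged.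

**Compound list**

1 | 2H-pyran-2-one | O=C1C=CC=CO1 | starting material
2 | but-3-en-2-one (methyl vinyl ketone) | CC(=O)C=C | starting material
3 | (1R,4R,7R)-7-acetyl-2-oxabicyclo[2.2.2]oct-5-en-3-one; acetyl on the two-carbon bridge next to the oxygen-bearing bridgehead, endo (syn to the C5=C6 bridge) | CC(=O)[C@@H]1C[C@@H]2C=C[C@H]1OC2=O | intermediate
4 | (1S,4R,5R,6R,7R)-7-acetyl-5,6-epoxy-2-oxabicyclo[2.2.2]octan-3-one; epoxide oxygen on the face of the lactone bridge | CC(=O)[C@@H]1C[C@@H]2[C@H]3O[C@H]3[C@H]1OC2=O | intermediate
5 | (1S,4R,5R,6R,7R)-7-acetoxy-5,6-epoxy-2-oxabicyclo[2.2.2]octan-3-one; epoxide oxygen on the face of the lactone bridge, acetoxy group on the other side of its bridge | CC(=O)O[C@@H]1C[C@@H]2[C@H]3O[C@H]3[C@H]1OC2=O | intermediate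
6 | methyl 5-acetoxy-2,3-epoxy-4-hydroxycyclohexane-1-carboxylate; ester group, epoxide oxygen and 4-OH on one face, 5-acetoxy on the other | COC(=O)[C@@H]1C[C@@H](OC(C)=O)[C@H](O)[C@@H]2O[C@H]12 | intermediate
7 | methyl (3R,4S,5R)-3,4,5-trihydroxycyclohex-1-ene-1-carboxylate (methyl shikimate) | COC(=O)C1=C[C@@H](O)[C@@H](O)[C@H](O)C1 | intermediate
8 | methyl 3,4-O-(1-methoxyethylidene)shikimate; cyclic orthoacetate on the cis-3,4-diol, both epimers at the orthoester carbon, 5-OH free | COC(=O)C1=C[C@H]2OC(C)(OC)O[C@H]2[C@H](O)C1 | intermediate
9 | methyl (3R,4S,5R)-3-acetoxy-4,5-dihydroxycyclohex-1-ene-1-carboxylate | COC(=O)C1=C[C@@H](OC(C)=O)[C@@H](O)[C@H](O)C1 | intermediate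
10 | (R)-2-methylbutanoic acid | CC[C@@H](C)C(=O)O | starting material
11 | methyl (3R,4S,5R)-3-acetoxy-4-hydroxy-5-{[(2R)-2-methylbutanoyl]oxy}cyclohex-1-ene-1-carboxylate | COC(=O)C1=C[C@@H](OC(C)=O)[C@@H](O)[C@H](OC(=O)[C@H](C)CC)C1 | intermediate
12 | methyl (3R,4S,5R)-3-acetoxy-4,5-bis{[(2R)-2-methylbutanoyl]oxy}cyclohex-1-ene-1-carboxylate | CC[C@@H](C)C(=O)O[C@@H]1[C@H](OC(C)=O)C=C(C(=O)OC)C[C@H]1OC(=O)[C@H](C)CC | target

**Step count**

Total steps: 5. Longest linear sequence: 5 steps (1 → 3 → 5 → 7 → 9 → 12).

**Steps most likely to fail**

Step 1 (Proposed new method). The pyranone may be too weak a diene, may tie up the Lewis acid through its own carbonyl group, or may add with poor regio- or enantiocontrol. The fallback uses known chemistry and sets out from 1 and 2. The two are joined without catalyst under pressure (about 12 kbar, CH2Cl2, room temperature), a known mode of 2-pyranone cycloaddition to electron-poor alkenes that keeps the CO2 bridge. This should give 3 as a racemate, that is, together with its mirror image, (1S,4S,7S)-7-acetyl-2-oxabicyclo[2.2.2]oct-5-en-3-one F1. Preparative chromatography on a chiral stationary phase (cellulose tris(3,5-dimethylphenylcarbamate)) should separate the two, and the route is rejoined at 3. The source of absolute configuration thus changes from catalysis to resolution.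

Step 2. The Baeyer–Villiger oxidation, whose migrating carbon carries a β-acyloxy group, may lag far behind the epoxidation, and the epoxide may be opened by 3-chlorobenzoic acid during the long exposure. The fallback sets out from 3 and separates the two oxidations with two orthogonal reagents. The ketone alone is oxidised with Me3SiOOSiMe3 and catalytic Me3SiOSO2CF3 in CH2Cl2 at low temperature, an electrophilic peroxide system that leaves C=C bonds untouched, to give (1R,4R,7R)-7-acetoxy-2-oxabicyclo[2.2.2]oct-5-en-3-one F2. Its alkene is then epoxidised with dimethyldioxirane in acetone under neutral, acid-free conditions, again from the face of the lactone bridge, and the route is rejoined at 5.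

Step 4. The orthoester may open with poor regiocontrol (acetate on O4), or the 5-OH may be acetylated through a mixed orthoester. The fallback sets out from 7 and replaces regioselective opening by protection. The trans-diequatorial 4,5-diol is masked as its butane-2,3-diacetal (butane-2,3-dione, HC(OMe)3, camphorsulfonic acid, MeOH, reflux) to give methyl 4,5-O-(2,3-dimethoxybutane-2,3-diyl)shikimate F3. The only free hydroxyl is acetylated (Ac2O, pyridine) to give methyl 3-O-acetyl-4,5-O-(2,3-dimethoxybutane-2,3-diyl)shikimate F4. The diacetal is then removed with CF3CO2H/H2O (9:1), and the route is rejoined at 9.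

Further compounds
F1 | step 1 | (1S,4S,7S)-7-acetyl-2-oxabicyclo[2.2.2]oct-5-en-3-one | CC(=O)[C@H]1C[C@H]2C=C[C@@H]1OC2=O
F2 | step 2 | (1R,4R,7R)-7-acetoxy-2-oxabicyclo[2.2.2]oct-5-en-3-one | CC(=O)O[C@@H]1C[C@@H]2C=C[C@H]1OC2=O
F3 | step 4 | methyl 4,5-O-(2,3-dimethoxybutane-2,3-diyl)shikimate (both methoxy groups axial, 3-OH free) | COC(=O)C1=C[C@@H](O)[C@H]2O[C@](C)(OC)[C@@](C)(OC)O[C@@H]2C1
F4 | step 4 | methyl 3-O-acetyl-4,5-O-(2,3-dimethoxybutane-2,3-diyl)shikimate | COC(=O)C1=C[C@@H](OC(C)=O)[C@H]2O[C@](C)(OC)[C@@](C)(OC)O[C@@H]2C1
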